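## Structural features

The target is a flavone: benzo ring A (C4a, C5 to C8, C8a) is fused to a 4-pyranone ring C (O1, C2, C3, C4), and aryl ring B is attached to C2 through the C2–C1' bond. Ring A carries hydroxyl groups at C5 and C7 and a methoxy group at C8; ring B carries a hydroxyl group at C2' and methoxy groups at C4' and C5'. The molecule has no stereocentre, so there are no neighbouring stereocentres to relate and the whole task is one of regiochemistry. The fragile features are the electron-rich polyphenol (air-sensitive as its phenoxides), the tendency of 5-hydroxy-8-methoxyflavones to equilibrate with the 6-methoxy isomers by ring opening and reclosure in hot strong acid, and, in the intermediates, an acid-labile aryl 1-arylvinyl ether and aryl silyl ethers that can be cleaved by base or move to a neighbouring phenoxide. The real difficulty lies in ring A, where four oxygen atoms (on C5, C7, C8 and C8a) must be told apart so that only O8 is methylated, while three phenols stay distinguishable from three methyl ethers up to the last step. The key step exploits the chain C4–C4a–C8a–O1–C2=C3 that exists once O1 of ring A is joined to C2 as an enol ether: the formyl carbon C4 and the unsubstituted alkene terminus C3 are then in a 1,6-relationship, so a radical centred on C4 can close ring C by forming C3–C4.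

## Logic of the disconnections

16 to 15. The three O–Si bonds (at O5, O7 and O2') are cut. Free phenols would quench oxygen-centred radicals in the preceding step, and silyl ethers carry no benzylic or acetal C–H bond. The gain is a single global deprotection at the end that leaves the three methyl ethers alone. The forward step must avoid strong acid and strong base, so buffered fluoride is used.

15 to 14. The C3–C4 bond of ring C is cut, the only C–C bond of the pyranone that lies outside an aromatic ring. This opens ring C and leaves the two aromatic halves joined through O1–C2 alone. The atom mapping was checked and is consistent: the formyl carbon of 14 becomes C4, the carbon bearing the enol ether oxygen becomes C8a, and the substituents land at C5, C7 and C8 as required. The forward step must abstract the formyl hydrogen, close 6-endo and not 5-exo, and end by oxidation in a medium free of water and acid. One change of design is made: the two ring A silyl ethers in 14 and 15 are triisopropylsilyl and not tert-butyldimethylsilyl. They resist base, peroxide and silyl migration through the ring A sequence, and they shield the one free ring A position (C6) from electrophilic iodine in the key step.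

14 to 8 and 13. The O1–C2 bond is cut on the vinyl side. This gives two aromatic building blocks of similar size and makes the route convergent. The forward step must form a C–O bond at a phenol flanked by a formyl and a methoxy group under neutral conditions, and boron in 13 must sit on the internal vinyl carbon.

13 to 12, 11, 10 and 9. The C–B bond, then the enol O–S bond, then the O–Si bond are cut. The methyl ketone fixes the position of boron without any regiochemical question. Hydroboration of the corresponding aryl alkyne would be the shorter-looking way, but it is not reliable for internal borylation with so electron-rich an arene. The gain is a purchasable acetophenone 9. The forward demand is that enolate 11 is trapped cold, before silicon can move from the aryl oxygen to the enolate oxygen.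

8 to 7. The aryl–CHO bond is cut. In 7 the free hydroxyl has only one open ortho position, so a phenoxide-directed formylation can only go there. The demand is that this works next to a bulky silyloxy group.

7 to 6 and 5. The O–CH3 bond is cut and a benzyl group is put on the oxygen that is free in 7. The methoxy group must end up between a free hydroxyl and a silyloxy group, so the two ortho oxygens of 1 have to differ when the methyl group is introduced. A plan that only silylates, oxidises, methylates and formylates 1 cannot work: it passes through a symmetrical tris-silyl ether with no free phenol to direct the formylation, or through a catechol that would be methylated on the wrong oxygen. The benzyl group corrects this. The forward demand is methylation of a doubly flanked phenol without silyl migration.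

5 to 4 and 3. The aryl C–O bond of the future O8 is traced back to the aryl–CHO bond. The formyl group of 1 thus serves as the placeholder for the fourth ring A oxygen. The forward demand is aryl, not hydrogen, migration in the peracid oxidation, which the three donor oxygens secure.

3 to 2 and 1. The O–benzyl bond and two O–Si bonds are cut. Chelation to the formyl group differentiates the hydroxyls of 1: the para and one ortho hydroxyl are silylated and the chelated one is benzylated. The forward demand is clean bis-silylation.

## Other disconnections considered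

Alternative 1: The cut runs through ring A at C8–C8a and C4a–C5, so ring A would be built last on a preformed 2-aryl-4-pyranone. In the forward step the electron-rich diene A3 (1,4-dimethoxy-1,3-bis(trimethylsilyloxy)buta-1,3-diene) would add to the sulfonyl-bearing pyranone A2 (2-[2-(benzyloxy)-4,5-dimethoxyphenyl]-5-tosyl-4H-pyran-4-one). Its methoxy-bearing terminus would bond to C8a and its ketene acetal carbon to C4a. Loss of p-toluenesulfinic acid, methanol and the silyl groups would aromatise ring A to A1, and one hydrogenolysis would give the target.
- In its favour: the partners are polarity-matched (nucleophilic diene, sulfone-activated enone), which is a sounder mechanistic footing than joining two donor carbons, and here the alternative is the better. The ring A oxygen pattern comes from the diene, no ring A phenol needs protection, and the step count should equal or beat the chosen route.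
- Against it here: a 4-pyranone double bond is a reluctant dienophile even with the sulfone, and the reaction may stop at the conjugate adduct. The aromatisation has a choice of leaving groups and could expel the C8 methoxy group instead of the ketal methoxy group at C5, erasing the substituent that is hardest to place. A2 and the moisture-sensitive A3 both have to be made.
- Comparison: the alternative forms two C–C bonds and ring A at once; the chosen plan forms one C–C bond and ring C. The chosen plan fixes every ring A oxygen by covalent steps before the key step, and that certainty of regiochemistry is why it is kept.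

Alternative 2: The cut is the C2–C1' bond. Ring B would be delivered to a chromone through an ester tether. In A5 (2-bromo-4,5-dimethoxyphenyl 5,7-bis(benzyloxy)-8-methoxy-4-oxo-4H-chromene-3-carboxylate), zerovalent palladium formed from Pd(OAc)2 and tricyclohexylphosphine would insert into the C–Br bond. Carbonate- and pivalate-assisted metalation of the chromone C2–H and reductive elimination would give lactone A4.
- In its favour: intramolecular direct arylation closing a six-membered lactone is an established reaction type, so this key step rests on firmer precedent than the radical closure chosen here; on this point the alternative is the better. The regiochemistry is certain because C2–H is the only C–H bond within reach.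
- Against it here: the tether is not part of the target. The lactone must be opened and the C3 carboxyl group removed, and hydroxide strong enough for that can also open the pyranone at C2. Two benzyl ethers must then be removed. Ring A needs the same 5,7,8-oxygenation as in the chosen route, so nothing is saved there.
- Comparison: the alternative forms C2–C1' and a ring that is later destroyed; the chosen plan forms ring C itself. On step economy the alternative is the poorer, with three operations after the key step against one.

Alternative 3: The cut is the O1–C8a bond. In A7 (1-[4-(benzyloxy)-2,5-dihydroxyphenyl]-3-[2-(benzyloxy)-4,5-dimethoxyphenyl]propane-1,3-dione), Ag2O would oxidise the hydroquinone to the acylquinone. The enol oxygen of the diketone would add to C8a and close ring C, and tautomerisation would give the 5,8-dihydroxyflavone A6. Methylation of the unchelated 8-hydroxyl and hydrogenolysis would finish the synthesis.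
- In its favour: ring A needs only a 1,2,4-trioxygenated acetophenone, which is simpler than the tetraoxygenated aldehyde 8; here the alternative is the better. The closure is a polarity-matched oxa-conjugate addition, the diketone comes from standard Claisen chemistry, and the step count should be about equal.
- Against it here: acylquinones are very electrophilic and prone to hydration, self-condensation and over-oxidation, and the electron-rich ring B and the enol are themselves open to oxidation by Ag2O. The 5- and 8-hydroxyl groups must then be told apart (chelation of the 5-hydroxyl should allow it, but it is one more selective step), and two benzyl ethers remain.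
- Comparison: the alternative forms a C–O bond by a polar step and the chosen plan a C–C bond by a radical step. The alternative leaves the ring A pattern unfinished until after the key step, whereas the chosen plan has it complete beforehand and needs only one deprotection afterwards.

Key step: step 11

Remark on the chemistry (assumption): 1-(2-hydroxy-4,5-dimethoxyphenyl)ethan-1-one (9) and both silyl chlorides are taken as purchasable; ring A carries triisopropylsilyl ethers and ring B keeps the tert-butyldimethylsilyl ether.

## Route

Step 1
Reactants: 1 2,4,6-trihydroxybenzaldehyde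
Product: 2 2-hydroxy-4,6-bis[(triisopropylsilyl)oxy]benzaldehyde
Conditions: iPr3SiCl (2.05 equiv), imidazole, DMF, 0 °C to rt
Reagents that add atoms: triisopropylsilyl chloride, CC(C)[Si](Cl)(C(C)C)C(C)C
Why: Silyl ether formation at phenols: the para hydroxyl and one of the two equivalent ortho hydroxyls are silylated, while the last hydroxyl stays chelated to the formyl oxygen and is too weakly nucleophilic to react with the bulky chlorosilane at this stoichiometry.

Step 2
Reactants: 2 2-hydroxy-4,6-bis[(triisopropylsilyl)oxy]benzaldehyde
Product: 3 2-(benzyloxy)-4,6-bis[(triisopropylsilyl)oxy]benzaldehyde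
Conditions: BnOH, PPh3, DIAD, THF, 0 °C to rt
Reagents that add atoms: benzyl alcohol, OCc1ccccc1
Why: Mitsunobu etherification: the chelated, fairly acidic salicylaldehyde hydroxyl is alkylated under neutral conditions, which spares the base-labile silyl ether para to the formyl group; the benzyl group marks this oxygen as the one that later becomes the free phenol.

Step 3
Reactants: 3 2-(benzyloxy)-4,6-bis[(triisopropylsilyl)oxy]benzaldehyde
Product: 5 2-(benzyloxy)-4,6-bis[(triisopropylsilyl)oxy]phenol, via aryl formate 4 (not isolated)
Conditions: mCPBA, CH2Cl2, 0 °C to rt; then Et3N, MeOH, 0 °C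
Reagents that add atoms: 3-chloroperoxybenzoic acid, O=C(OO)c1cccc(Cl)c1
Why: Baeyer–Villiger (Dakin-type) oxidation: in the peracid adduct the electron-rich trioxygenated aryl group migrates in preference to hydrogen, giving formate 4 with the new oxygen (the future O8) on the former formyl position; amine-catalysed methanolysis then frees the phenol without a strongly basic phenoxide stage.

Step 4
Reactants: 5 2-(benzyloxy)-4,6-bis[(triisopropylsilyl)oxy]phenol
Product: 6 1-(benzyloxy)-2-methoxy-3,5-bis[(triisopropylsilyl)oxy]benzene
Conditions: MeOH, PPh3, DIAD, THF, 0 °C to rt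
Reagents that add atoms: methanol, CO
Why: Mitsunobu O-methylation: the small methoxyphosphonium electrophile reaches the doubly flanked oxygen, and the cold, near-neutral conditions together with the bulk of the triisopropylsilyl group should prevent transfer of silicon from the neighbouring oxygen, which would misplace the methyl group.

Step 5
Reactants: 6 1-(benzyloxy)-2-methoxy-3,5-bis[(triisopropylsilyl)oxy]benzene
Product: 7 2-methoxy-3,5-bis[(triisopropylsilyl)oxy]phenol
Conditions: H2 (1 atm), Pd/C, EtOAc, rt
Reagents that add atoms: none
Why: Hydrogenolysis of the benzyl aryl ether over palladium metal; the aryl silyl ethers, the methyl ether and the arene are inert, and the phenol set free is the one flanked by the methoxy group and a ring hydrogen.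

Step 6
Reactants: 7 2-methoxy-3,5-bis[(triisopropylsilyl)oxy]phenol
Product: 8 2-hydroxy-3-methoxy-4,6-bis[(triisopropylsilyl)oxy]benzaldehyde
Conditions: MgCl2, Et3N, (CH2O)n, MeCN, reflux
Reagents that add atoms: paraformaldehyde (as formaldehyde), C=O
Why: Magnesium-mediated ortho-formylation of a phenol (Casnati–Skattebøl reaction): the magnesium phenoxide delivers formaldehyde to the only free ortho position and a second formaldehyde acts as hydride acceptor to give the aldehyde; the para position is outside this chelation control and is shielded by two silyloxy groups.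

Step 7
Reactants: 9 1-(2-hydroxy-4,5-dimethoxyphenyl)ethan-1-one
Product: 10 1-[2-(tert-butyldimethylsilyloxy)-4,5-dimethoxyphenyl]ethan-1-one
Conditions: tBuMe2SiCl, imidazole, DMF, rt to 40 °C
Reagents that add atoms: tert-butyldimethylsilyl chloride, CC(C)(C)[Si](C)(C)Cl
Why: Silylation of the only hydroxyl group; imidazole in DMF is sufficient to silylate a ketone-chelated phenol.

Step 8
Reactants: 10 1-[2-(tert-butyldimethylsilyloxy)-4,5-dimethoxyphenyl]ethan-1-one
Product: 12 1-[2-(tert-butyldimethylsilyloxy)-4,5-dimethoxyphenyl]ethenyl trifluoromethanesulfonate, via potassium enolate 11 (not isolated)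
Conditions: KN(SiMe3)2, THF, −78 °C; then 2-[N,N-bis(trifluoromethylsulfonyl)amino]-5-chloropyridine, −78 °C
Reagents that add atoms: 2-[N,N-bis(trifluoromethylsulfonyl)amino]-5-chloropyridine, O=S(=O)(N(c1ccc(Cl)cn1)S(=O)(=O)C(F)(F)F)C(F)(F)F
Why: Kinetic enolisation of the methyl ketone and O-sulfonylation of the enolate (enol triflate formation): only the methyl group can be deprotonated, so the alkene is necessarily 1,1-disubstituted, and the pyridyl triflimide reacts at −78 °C before silicon can move to the enolate oxygen.

Step 9
Reactants: 12 1-[2-(tert-butyldimethylsilyloxy)-4,5-dimethoxyphenyl]ethenyl trifluoromethanesulfonate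
Product: 13 tert-butyl{4,5-dimethoxy-2-[1-(4,4,5,5-tetramethyl-1,3,2-dioxaborolan-2-yl)ethenyl]phenoxy}dimethylsilane
Conditions: B2pin2, PdCl2(dppf) (3 mol%), KOAc, 1,4-dioxane, 80 °C
Reagents that add atoms: bis(pinacolato)diboron, CC1(C)OB(OC1(C)C)B1OC(C)(C)C(C)(C)O1
Why: Miyaura borylation of an alkenyl triflate: zerovalent palladium inserts into the C–O bond of the triflate, the acetate-bound divalent palladium transmetalates with the diboron, and reductive elimination places boron on the carbon that bore the triflate.

Step 10
Reactants: 8 2-hydroxy-3-methoxy-4,6-bis[(triisopropylsilyl)oxy]benzaldehyde; 13 tert-butyl{4,5-dimethoxy-2-[1-(4,4,5,5-tetramethyl-1,3,2-dioxaborolan-2-yl)ethenyl]phenoxy}dimethylsilane (2.5 equiv)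
Product: 14 2-({1-[2-(tert-butyldimethylsilyloxy)-4,5-dimethoxyphenyl]ethenyl}oxy)-3-methoxy-4,6-bis[(triisopropylsilyl)oxy]benzaldehyde
Conditions: Cu(OAc)2 (2 equiv), pyridine, 4 Å MS, CH2Cl2, dry air, rt to 40 °C
Reagents that add atoms: none
Why: Copper-mediated oxidative C–O coupling of a phenol with an alkenylboronate (Chan–Lam type): the divalent copper phenoxide takes the alkenyl group from boron, and oxidation to trivalent copper followed by reductive elimination forms O1–C2. The reaction runs near room temperature without protic acid, so the formyl group, the silyl ethers and the new enol ether should survive; the boron-bearing carbon becomes C2, which delivers the 1,1-disubstituted alkene needed next.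

Step 11
Reactants: 14 2-({1-[2-(tert-butyldimethylsilyloxy)-4,5-dimethoxyphenyl]ethenyl}oxy)-3-methoxy-4,6-bis[(triisopropylsilyl)oxy]benzaldehyde
Product: 15 2-[2-(tert-butyldimethylsilyloxy)-4,5-dimethoxyphenyl]-8-methoxy-5,7-bis[(triisopropylsilyl)oxy]-4H-chromen-4-one
Conditions: Bu4NI (20 mol%), t-BuOOH (anhydrous, in decane, 3 equiv), PhCl, 80 °C, Ar
Reagents that add atoms: none
Why: Proposed new method: iodide reduces tert-butyl hydroperoxide to tert-butoxyl (and, by exchange, tert-butylperoxyl) radicals, which abstract the formyl hydrogen of 14 to give an aroyl radical that does not lose CO; this radical adds to the unsubstituted CH2 terminus (C3) of the enol ether, forming C3–C4 and closing ring C, and the resulting C2 radical is oxidised (by hypoiodite, iodine or hydroperoxide) to the O1-stabilised cation, which loses the C3 proton to give 15. The closest known reaction type is the peroxide-driven acyl radical cyclisation of 2-(allyloxy)benzaldehydes to chroman-4-ones, together with Bu4NI/t-BuOOH oxidative functionalisation of aldehyde C–H bonds; closure onto an aryl 1-arylvinyl ether with rearomatising termination has not been shown. Ring C closes in the 6-endo-trig mode. No stereocentre is formed. The step needs 6-endo over 5-exo closure, which the 1,1-disubstituted alkene secures: attack at C3 gives a tertiary radical stabilised by O1 and ring B, attack at C2 a primary radical next to a quaternary carbon, and that primary β-keto radical could in any case reach the same six-membered radical by a 1,2-acyl shift (Dowd–Beckwith type). It also needs hydrogen abstraction at the formyl group alone, which is secured by capping every phenol as a silyl ether without benzylic or acetal C–H bonds; the triisopropylsilyl groups also shield the only free ring A position (C6) from iodination. A polar closure is not available because C3 and C4 are both donor-type carbons, so the union is made through the acyl radical, and the medium is kept anhydrous and neutral to spare the enol ether.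

Step 12
Reactants: 15 2-[2-(tert-butyldimethylsilyloxy)-4,5-dimethoxyphenyl]-8-methoxy-5,7-bis[(triisopropylsilyl)oxy]-4H-chromen-4-one
Product: 16 5,7-dihydroxy-2-(2-hydroxy-4,5-dimethoxyphenyl)-8-methoxy-4H-chromen-4-one
Conditions: Bu4NF (3.5 equiv), AcOH (4 equiv), THF, 0 °C to rt
Reagents that add atoms: none
Why: Fluoride-induced cleavage of the three aryl silyl ethers; acetic acid buffers the phenoxides, so the electron-rich flavone is not exposed to strong base, and the methyl ethers and the pyranone are untouched.

## Compound list

1 | 2,4,6-trihydroxybenzaldehyde | O=Cc1c(O)cc(O)cc1O | starting material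
2 | 2-hydroxy-4,6-bis[(triisopropylsilyl)oxy]benzaldehyde | O=Cc1c(O)cc(O[Si](C(C)C)(C(C)C)C(C)C)cc1O[Si](C(C)C)(C(C)C)C(C)C | intermediate
3 | 2-(benzyloxy)-4,6-bis[(triisopropylsilyl)oxy]benzaldehyde | O=Cc1c(OCc2ccccc2)cc(O[Si](C(C)C)(C(C)C)C(C)C)cc1O[Si](C(C)C)(C(C)C)C(C)C | intermediate
4 | 2-(benzyloxy)-4,6-bis[(triisopropylsilyl)oxy]phenyl formate | O=COc1c(OCc2ccccc2)cc(O[Si](C(C)C)(C(C)C)C(C)C)cc1O[Si](C(C)C)(C(C)C)C(C)C | intermediate (not isolated)
5 | 2-(benzyloxy)-4,6-bis[(triisopropylsilyl)oxy]phenol | Oc1c(OCc2ccccc2)cc(O[Si](C(C)C)(C(C)C)C(C)C)cc1O[Si](C(C)C)(C(C)C)C(C)C | intermediate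
6 | 1-(benzyloxy)-2-methoxy-3,5-bis[(triisopropylsilyl)oxy]benzene | COc1c(OCc2ccccc2)cc(O[Si](C(C)C)(C(C)C)C(C)C)cc1O[Si](C(C)C)(C(C)C)C(C)C | intermediate
7 | 2-methoxy-3,5-bis[(triisopropylsilyl)oxy]phenol | COc1c(O)cc(O[Si](C(C)C)(C(C)C)C(C)C)cc1O[Si](C(C)C)(C(C)C)C(C)C | intermediate
8 | 2-hydroxy-3-methoxy-4,6-bis[(triisopropylsilyl)oxy]benzaldehyde | O=Cc1c(O[Si](C(C)C)(C(C)C)C(C)C)cc(O[Si](C(C)C)(C(C)C)C(C)C)c(OC)c1O | intermediate
9 | 1-(2-hydroxy-4,5-dimethoxyphenyl)ethan-1-one | COc1cc(O)c(C(C)=O)cc1OC | starting material
10 | 1-[2-(tert-butyldimethylsilyloxy)-4,5-dimethoxyphenyl]ethan-1-one | COc1cc(O[Si](C)(C)C(C)(C)C)c(C(C)=O)cc1OC | intermediate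
11 | potassium 1-[2-(tert-butyldimethylsilyloxy)-4,5-dimethoxyphenyl]ethen-1-olate | [K+].[O-]C(=C)c1cc(OC)c(OC)cc1O[Si](C)(C)C(C)(C)C | intermediate (not isolated)
12 | 1-[2-(tert-butyldimethylsilyloxy)-4,5-dimethoxyphenyl]ethenyl trifluoromethanesulfonate | COc1cc(O[Si](C)(C)C(C)(C)C)c(C(=C)OS(=O)(=O)C(F)(F)F)cc1OC | intermediate
13 | tert-butyl{4,5-dimethoxy-2-[1-(4,4,5,5-tetramethyl-1,3,2-dioxaborolan-2-yl)ethenyl]phenoxy}dimethylsilane | COc1cc(O[Si](C)(C)C(C)(C)C)c(C(=C)B2OC(C)(C)C(C)(C)O2)cc1OC | intermediate
14 | 2-({1-[2-(tert-butyldimethylsilyloxy)-4,5-dimethoxyphenyl]ethenyl}oxy)-3-methoxy-4,6-bis[(triisopropylsilyl)oxy]benzaldehyde | O=Cc1c(O[Si](C(C)C)(C(C)C)C(C)C)cc(O[Si](C(C)C)(C(C)C)C(C)C)c(OC)c1OC(=C)c1cc(OC)c(OC)cc1O[Si](C)(C)C(C)(C)C | intermediate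
15 | 2-[2-(tert-butyldimethylsilyloxy)-4,5-dimethoxyphenyl]-8-methoxy-5,7-bis[(triisopropylsilyl)oxy]-4H-chromen-4-one | COc1cc(O[Si](C)(C)C(C)(C)C)c(-c2cc(=O)c3c(O[Si](C(C)C)(C(C)C)C(C)C)cc(O[Si](C(C)C)(C(C)C)C(C)C)c(OC)c3o2)cc1OC | intermediate
16 | 5,7-dihydroxy-2-(2-hydroxy-4,5-dimethoxyphenyl)-8-methoxy-4H-chromen-4-one | COc1cc(O)c(-c2cc(=O)c3c(O)cc(O)c(OC)c3o2)cc1OC | target

## Step count and least certain steps

Total step count: 12. Longest linear sequence: 9 steps (steps 1 to 6, then 10, 11 and 12); the ring B branch has 3 steps (7 to 9).

Step 11 (key step, proposed new method). The addition of the aroyl radical to the electron-rich enol ether is polarity-mismatched and may be slow. The acyl radical could then be intercepted by tert-butylperoxyl radicals or over-oxidised, oxygen radicals or iodine species could attack the enol ether, and traces of acid and water at 80 °C could hydrolyse it. Partial loss of a silyl group would release a phenol that inhibits the radical chain. The fallback uses known polar chemistry; it sets out from 8 and 12 and returns at 15.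
- Elimination of triflic acid from 12 with LiN(iPr)2 in THF at −78 °C should give tert-butyl(2-ethynyl-4,5-dimethoxyphenoxy)dimethylsilane F1.
- F1, deprotonated in situ with n-BuLi (2.2 equiv, the first equivalent deprotonating the phenol), should add to the formyl group of 8 at −78 °C to give racemic 2-{3-[2-(tert-butyldimethylsilyloxy)-4,5-dimethoxyphenyl]-1-hydroxyprop-2-yn-1-yl}-6-methoxy-3,5-bis[(triisopropylsilyl)oxy]phenol F2.
- MnO2 in CH2Cl2 should oxidise the benzylic propargylic alcohol to 1-{2-hydroxy-3-methoxy-4,6-bis[(triisopropylsilyl)oxy]phenyl}-3-[2-(tert-butyldimethylsilyloxy)-4,5-dimethoxyphenyl]prop-2-yn-1-one F3.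
- Et2NH in EtOH at rt should close ring C by conjugate addition of the phenol oxygen to the ynone (6-endo-dig, by way of the β-amino enone) and give 15.

Step 10. Transmetalation from the pinacol boronate to copper may be slow at a phenol flanked by formyl and methoxy groups. Protodeboronation or homocoupling of the alkenylboronate and sequestration of copper by the salicylaldehyde chelate may then take over. The fallback replaces the C–O coupling by methylenation of an aryl ester; it sets out from 8 and returns at 14.
- tert-Butyldimethylsilyl 2-(tert-butyldimethylsilyloxy)-4,5-dimethoxybenzoate F4 (from double silylation of the commercial hydroxy acid) is converted with (COCl)2 and catalytic DMF into 2-(tert-butyldimethylsilyloxy)-4,5-dimethoxybenzoyl chloride F5.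
- Acylation of 8 (Et3N, DMAP, CH2Cl2) should give 2-formyl-6-methoxy-3,5-bis[(triisopropylsilyl)oxy]phenyl 2-(tert-butyldimethylsilyloxy)-4,5-dimethoxybenzoate F6.
- HC(OMe)3 with pyridinium p-toluenesulfonate in MeOH should mask the aldehyde as 2-(dimethoxymethyl)-6-methoxy-3,5-bis[(triisopropylsilyl)oxy]phenyl 2-(tert-butyldimethylsilyloxy)-4,5-dimethoxybenzoate F7.
- Cp2TiMe2 in toluene at 70 °C should methylenate the ester carbonyl to tert-butyl[2-(1-{2-(dimethoxymethyl)-6-methoxy-3,5-bis[(triisopropylsilyl)oxy]phenoxy}ethenyl)-4,5-dimethoxyphenoxy]dimethylsilane F8.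
- Base-buffered acetal cleavage (Et3SiOTf, 2,6-lutidine, CH2Cl2, 0 °C, then H2O) should free the aldehyde without protonating the enol ether and give 14.

Step 8. Silicon may transfer from the aryl oxygen to the enolate oxygen before sulfonylation, and the electron-rich 1-arylvinyl triflate may ionise during purification. The fallback avoids both the enolate and the triflate; it sets out from 10 and returns at 13.
- Triphenyl phosphite dibromide and Et3N in CH2Cl2 (−60 °C to rt) should convert the ketone into tert-butyl[2-(1-bromoethenyl)-4,5-dimethoxyphenoxy]dimethylsilane F9.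
- Palladium-catalysed borylation (B2pin2, PdCl2(dppf), KOAc, 1,4-dioxane, 80 °C) should then give 13.

Step 6. Formylation may stall because the only free ortho position lies next to a bulky silyloxy group, leaving starting phenol or methylene-bridged dimers. The fallback uses directed metalation; it sets out from 7 and returns at 8.
- MeOCH2Cl and iPr2NEt should give 2-methoxy-1-(methoxymethoxy)-3,5-bis[(triisopropylsilyl)oxy]benzene F10.
- n-BuLi with TMEDA in THF (−78 to −40 °C) should lithiate the position ortho to the acetal oxygen, and DMF should give 3-methoxy-2-(methoxymethoxy)-4,6-bis[(triisopropylsilyl)oxy]benzaldehyde F11.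
- Catalytic HCl in MeOH at 0 °C should remove the methoxymethyl group and give 8.

## Further compounds

F1 | step 11 | tert-butyl(2-ethynyl-4,5-dimethoxyphenoxy)dimethylsilane | C#Cc1cc(OC)c(OC)cc1O[Si](C)(C)C(C)(C)C
F2 | step 11 | racemic 2-{3-[2-(tert-butyldimethylsilyloxy)-4,5-dimethoxyphenyl]-1-hydroxyprop-2-yn-1-yl}-6-methoxy-3,5-bis[(triisopropylsilyl)oxy]phenol | COc1c(O)c(C(O)C#Cc2cc(OC)c(OC)cc2O[Si](C)(C)C(C)(C)C)c(O[Si](C(C)C)(C(C)C)C(C)C)cc1O[Si](C(C)C)(C(C)C)C(C)C
F3 | step 11 | 1-{2-hydroxy-3-methoxy-4,6-bis[(triisopropylsilyl)oxy]phenyl}-3-[2-(tert-butyldimethylsilyloxy)-4,5-dimethoxyphenyl]prop-2-yn-1-one | COc1c(O)c(C(=O)C#Cc2cc(OC)c(OC)cc2O[Si](C)(C)C(C)(C)C)c(O[Si](C(C)C)(C(C)C)C(C)C)cc1O[Si](C(C)C)(C(C)C)C(C)C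
F4 | step 10 | tert-butyldimethylsilyl 2-(tert-butyldimethylsilyloxy)-4,5-dimethoxybenzoate | COc1cc(O[Si](C)(C)C(C)(C)C)c(C(=O)O[Si](C)(C)C(C)(C)C)cc1OC
F5 | step 10 | 2-(tert-butyldimethylsilyloxy)-4,5-dimethoxybenzoyl chloride | COc1cc(O[Si](C)(C)C(C)(C)C)c(C(=O)Cl)cc1OC
F6 | step 10 | 2-formyl-6-methoxy-3,5-bis[(triisopropylsilyl)oxy]phenyl 2-(tert-butyldimethylsilyloxy)-4,5-dimethoxybenzoate | O=Cc1c(O[Si](C(C)C)(C(C)C)C(C)C)cc(O[Si](C(C)C)(C(C)C)C(C)C)c(OC)c1OC(=O)c1cc(OC)c(OC)cc1O[Si](C)(C)C(C)(C)C
F7 | step 10 | 2-(dimethoxymethyl)-6-methoxy-3,5-bis[(triisopropylsilyl)oxy]phenyl 2-(tert-butyldimethylsilyloxy)-4,5-dimethoxybenzoate | COC(OC)c1c(O[Si](C(C)C)(C(C)C)C(C)C)cc(O[Si](C(C)C)(C(C)C)C(C)C)c(OC)c1OC(=O)c1cc(OC)c(OC)cc1O[Si](C)(C)C(C)(C)C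
F8 | step 10 | tert-butyl[2-(1-{2-(dimethoxymethyl)-6-methoxy-3,5-bis[(triisopropylsilyl)oxy]phenoxy}ethenyl)-4,5-dimethoxyphenoxy]dimethylsilane | COC(OC)c1c(O[Si](C(C)C)(C(C)C)C(C)C)cc(O[Si](C(C)C)(C(C)C)C(C)C)c(OC)c1OC(=C)c1cc(OC)c(OC)cc1O[Si](C)(C)C(C)(C)C
F9 | step 8 | tert-butyl[2-(1-bromoethenyl)-4,5-dimethoxyphenoxy]dimethylsilane | COc1cc(O[Si](C)(C)C(C)(C)C)c(C(Br)=C)cc1OC
F10 | step 6 | 2-methoxy-1-(methoxymethoxy)-3,5-bis[(triisopropylsilyl)oxy]benzene | COCOc1cc(O[Si](C(C)C)(C(C)C)C(C)C)cc(O[Si](C(C)C)(C(C)C)C(C)C)c1OC
F11 | step 6 | 3-methoxy-2-(methoxymethoxy)-4,6-bis[(triisopropylsilyl)oxy]benzaldehyde | O=Cc1c(O[Si](C(C)C)(C(C)C)C(C)C)cc(O[Si](C(C)C)(C(C)C)C(C)C)c(OC)c1OCOC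
A1 | alternative 1 | 2-[2-(benzyloxy)-4,5-dimethoxyphenyl]-5,7-dihydroxy-8-methoxy-4H-chromen-4-one | COc1cc(OCc2ccccc2)c(-c2cc(=O)c3c(O)cc(O)c(OC)c3o2)cc1OC
A2 | alternative 1 | 2-[2-(benzyloxy)-4,5-dimethoxyphenyl]-5-(4-methylbenzenesulfonyl)-4H-pyran-4-one | COc1cc(OCc2ccccc2)c(-c2cc(=O)c(S(=O)(=O)c3ccc(C)cc3)co2)cc1OC
A3 | alternative 1 | 1,4-dimethoxy-1,3-bis(trimethylsilyloxy)buta-1,3-diene (double-bond geometry not defined) | COC=C(O[Si](C)(C)C)C=C(OC)O[Si](C)(C)C
A4 | alternative 2 | ring B lactone of 5,7-bis(benzyloxy)-2-(2-hydroxy-4,5-dimethoxyphenyl)-8-methoxy-4-oxo-4H-chromene-3-carboxylic acid | COc1cc2c(cc1OC)oc(=O)c1c2oc2c(OC)c(OCc3ccccc3)cc(OCc3ccccc3)c2c1=O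
A5 | alternative 2 | 2-bromo-4,5-dimethoxyphenyl 5,7-bis(benzyloxy)-8-methoxy-4-oxo-4H-chromene-3-carboxylate | COc1cc(Br)c(OC(=O)c2coc3c(OC)c(OCc4ccccc4)cc(OCc4ccccc4)c3c2=O)cc1OC
A6 | alternative 3 | 7-(benzyloxy)-2-[2-(benzyloxy)-4,5-dimethoxyphenyl]-5,8-dihydroxy-4H-chromen-4-one | COc1cc(OCc2ccccc2)c(-c2cc(=O)c3c(O)cc(OCc4ccccc4)c(O)c3o2)cc1OC
A7 | alternative 3 | 1-[4-(benzyloxy)-2,5-dihydroxyphenyl]-3-[2-(benzyloxy)-4,5-dimethoxyphenyl]propane-1,3-dione | COc1cc(OCc2ccccc2)c(C(=O)CC(=O)c2cc(O)c(OCc3ccccc3)cc2O)cc1OC
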